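**Retrosynthetic overview**

- The strategy rests on C3 of ring C, a fully substituted carbinol carbon that carries ring B, a hydroxyl, the O1–C2H2 arm and the C4 carbonyl. It is mapped onto an aryl(methoxycarbonyl)carbene that takes its OH from water and C2 from formaldehyde (C3–O and C2–C3 bonds, C3 stereocentre; no ring closed).
- Ring B diazo ester 10 comes from 4-bromo-3-methoxyphenol: MOM ether, deprotonative prenylation between the two oxygens, Br/Li exchange and oxalate acylation, tosylhydrazone, base.
- Ring A bromophenol 20 comes from 5-methoxyresorcinol: bis-MOM ether, directed bromination between the acetals, mono-deprotection, ortho C-prenylation.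
- After the key step, diol 14 is closed to glycidic ester 22, which phenol 20 opens at CH2 (O1–C2 bond). Ring C, the only ring formed, is then closed at C4–C4a by Parham cyclization of the aryl bromide onto the ester.
- Both MOM ethers are removed last.

Key step: step 6

Assumption: the (S) antipode of 3,3′-diiodo-BINOL on zirconium is taken to give the (S)-diol 14; if the sense of induction proves to be the reverse, the (R) ligand is used and nothing else changes.

Remark: the target is (3S). Compounds 14, 21, 22, 23 and 25 carry the same descriptor, because the priority order O > carbonyl carbon > CH2O > aryl holds throughout and no bond to this carbon is broken after step 6.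

**Route**

Step 1
Reactants: 1 4-bromo-3-methoxyphenol
Product: 2 1-bromo-2-methoxy-4-(methoxymethoxy)benzene
Conditions: NaH, MOMCl, DMF, 0 °C → rt
Reagents that add atoms: chloromethyl methyl ether, COCCl
Why: Williamson-type O-alkylation of the sodium phenoxide gives the MOM acetal, which is stable to the organolithium steps and serves as a metalation director in step 2.

Step 2
Reactants: 2 1-bromo-2-methoxy-4-(methoxymethoxy)benzene; 3 prenyl bromide (1-bromo-3-methylbut-2-ene)
Product: 5 1-bromo-2-methoxy-4-(methoxymethoxy)-3-(3-methylbut-2-en-1-yl)benzene, via aryllithium 4 (not isolated)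
Conditions: lithium 2,2,6,6-tetramethylpiperidide (LiTMP, from the amine and n-BuLi), THF, −78 °C; then CuBr·SMe2 (20 mol%), 3, −78 → −20 °C
Reagents that add atoms: none
Why: Directed ortho-metalation: the hydrogen flanked by the methoxy and methoxymethoxy groups is the most acidic ring position and is meta to bromine, so the hindered amide base should remove it without Br/Li exchange or aryne formation, and copper-assisted SN2 allylation of 4 places the linear prenyl group there.

Step 3
Reactants: 5 1-bromo-2-methoxy-4-(methoxymethoxy)-3-(3-methylbut-2-en-1-yl)benzene; 6 dimethyl oxalate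
Product: 8 methyl 2-[2-methoxy-4-(methoxymethoxy)-3-(3-methylbut-2-en-1-yl)phenyl]-2-oxoacetate, via aryllithium 7 (not isolated)
Conditions: n-BuLi, THF, −78 °C; cannulated into 6 (3 equiv), THF, −78 °C; aq NH4Cl
Reagents that add atoms: none
Why: Bromine–lithium exchange followed by acylation of the aryllithium with excess oxalate diester (inverse addition) should stop at the aryl glyoxylate, because the tetrahedral adduct persists at low temperature.

Step 4
Reactants: 8 methyl 2-[2-methoxy-4-(methoxymethoxy)-3-(3-methylbut-2-en-1-yl)phenyl]-2-oxoacetate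
Product: 9 methyl 2-[2-methoxy-4-(methoxymethoxy)-3-(3-methylbut-2-en-1-yl)phenyl]-2-[2-(4-methylbenzenesulfonyl)hydrazinylidene]acetate
Conditions: TsNHNH2, MeOH, 60 °C
Reagents that add atoms: p-toluenesulfonyl hydrazide, Cc1ccc(cc1)S(=O)(=O)NN
Why: Condensation of the activated ketone carbonyl of an α-keto ester with the sulfonyl hydrazide (hydrazone formation) is selective over the ester and needs no strong acid, so the MOM ether survives.

Step 5
Reactants: 9 methyl 2-[2-methoxy-4-(methoxymethoxy)-3-(3-methylbut-2-en-1-yl)phenyl]-2-[2-(4-methylbenzenesulfonyl)hydrazinylidene]acetate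
Product: 10 methyl 2-diazo-2-[2-methoxy-4-(methoxymethoxy)-3-(3-methylbut-2-en-1-yl)phenyl]acetate
Conditions: DBU, CH2Cl2, 0 °C → rt
Reagents that add atoms: none
Why: Bamford–Stevens elimination of sulfinate from the deprotonated tosylhydrazone gives the aryldiazoacetate, which is stabilised by the ester and can be handled at room temperature.

Step 6
Reactants: 10 methyl 2-diazo-2-[2-methoxy-4-(methoxymethoxy)-3-(3-methylbut-2-en-1-yl)phenyl]acetate; 11 formaldehyde; 12 water
Product: 14 methyl (2S)-2,3-dihydroxy-2-[2-methoxy-4-(methoxymethoxy)-3-(3-methylbut-2-en-1-yl)phenyl]propanoate, via enol 13 (not isolated)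
Conditions: Rh2(OAc)4 (2 mol%), Zr(Ot-Bu)4/(S)-3,3′-diiodo-BINOL (15 mol%), 11 (monomeric, from cracked paraformaldehyde, 5 equiv, cold CH2Cl2 solution), 12 (2 equiv), CH2Cl2, −20 → 0 °C, 10 added slowly by syringe pump
Reagents that add atoms: none
Why: Proposed new method: Rh2(OAc)4 turns 10 into an electrophilic donor/acceptor carbene whose carbon is attacked by water (or by formaldehyde hydrate) to give a protic oxonium ylide in equilibrium with enol 13, and before the 1,2-proton shift that would end in the mandelate this enol adds through carbon to formaldehyde held on the chiral zirconium BINOLate, so that C3–O and C2–C3 form in one operation. The closest known reaction types are the Rh2(OAc)4/zirconium BINOLate three-component coupling of aryldiazoacetates, alcohols and aryl aldehydes (aldol-type trapping of oxonium ylides to quaternary α-alkoxy-β-hydroxy esters) and the racemic Rh2(OAc)4 trapping of water-derived ylides of cyclic diazo amides by formaldehyde; combining water as O–H donor, formaldehyde as acceptor and enantiocontrol on an acyclic aryldiazoacetate is the untested part. No ring is closed. The one new stereocentre (future C3, S) is set by the BINOLate-bound zirconium, which is expected to hold the enol through its hydroxyl and ester oxygens and to deliver formaldehyde to one enantiotopic face. The step needs chemoselectivity for O–H ylide formation over cyclopropanation of the prenyl alkene, C–H insertion into the ortho-methoxy group and carbonyl-ylide formation with formaldehyde; the much faster O–H capture by donor/acceptor rhodium carbenes, the trisubstituted and remote alkene and the limited excess of monomeric formaldehyde should secure it. Slow addition of 10 keeps the carbene concentration low, and the excess of Lewis-acid-bound formaldehyde should let C–C bond formation outrun proton transfer.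

Step 7
Reactants: 15 5-methoxyresorcinol
Product: 16 1-methoxy-3,5-bis(methoxymethoxy)benzene
Conditions: NaH, MOMCl, DMF, 0 °C → rt
Reagents that add atoms: chloromethyl methyl ether, COCCl
Why: Double O-alkylation of the bis-phenoxide gives a symmetric bis-acetal whose two MOM groups jointly direct the next metalation.

Step 8
Reactants: 16 1-methoxy-3,5-bis(methoxymethoxy)benzene
Product: 18 2-bromo-5-methoxy-1,3-bis(methoxymethoxy)benzene, via aryllithium 17 (not isolated)
Conditions: n-BuLi, THF, 0 °C; BrCl2C–CCl2Br, −78 °C → rt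
Reagents that add atoms: 1,2-dibromo-1,1,2,2-tetrachloroethane, BrC(Cl)(Cl)C(Cl)(Cl)Br
Why: Directed ortho-metalation takes place at the carbon flanked by both chelating MOM groups in preference to the positions next to the methoxy group, and the aryllithium is brominated by halogen transfer from the polyhaloethane.

Step 9
Reactants: 18 2-bromo-5-methoxy-1,3-bis(methoxymethoxy)benzene
Product: 19 2-bromo-5-methoxy-3-(methoxymethoxy)phenol
Conditions: HCl (cat.), MeOH, 0 °C → rt, stopped at partial conversion; recovered 18 returned to the step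
Reagents that add atoms: none
Why: Acid-catalysed acetal methanolysis of one of two equivalent MOM groups is a statistical desymmetrisation that can give only one mono-phenol, and unchanged 18 is recyclable.

Step 10
Reactants: 19 2-bromo-5-methoxy-3-(methoxymethoxy)phenol; 3 prenyl bromide (1-bromo-3-methylbut-2-ene)
Product: 20 2-bromo-5-methoxy-3-(methoxymethoxy)-6-(3-methylbut-2-en-1-yl)phenol
Conditions: NaH, toluene, 0 °C; 3, rt
Reagents that add atoms: none
Why: Ortho-selective C-allylation of a sodium phenoxide: in a non-polar solvent the tight ion pair delivers the allylic halide to the ortho carbon, and since the other ortho position carries bromine the prenyl group should enter only between the hydroxyl and the methoxy group.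

Step 11
Reactants: 14 methyl (2S)-2,3-dihydroxy-2-[2-methoxy-4-(methoxymethoxy)-3-(3-methylbut-2-en-1-yl)phenyl]propanoate
Product: 22 methyl (2S)-2-[2-methoxy-4-(methoxymethoxy)-3-(3-methylbut-2-en-1-yl)phenyl]oxirane-2-carboxylate, via mesylate 21 (not isolated)
Conditions: MsCl, Et3N, CH2Cl2, −20 °C; then DBU, 0 °C → rt
Reagents that add atoms: none
Why: Selective sulfonylation of the primary hydroxyl and 3-exo-tet displacement by the tertiary alkoxide (intramolecular Williamson epoxide closure) break no bond to the stereocentre, so its configuration is retained.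

Step 12
Reactants: 22 methyl (2S)-2-[2-methoxy-4-(methoxymethoxy)-3-(3-methylbut-2-en-1-yl)phenyl]oxirane-2-carboxylate; 20 2-bromo-5-methoxy-3-(methoxymethoxy)-6-(3-methylbut-2-en-1-yl)phenol
Product: 23 methyl (2S)-3-[2-bromo-5-methoxy-3-(methoxymethoxy)-6-(3-methylbut-2-en-1-yl)phenoxy]-2-hydroxy-2-[2-methoxy-4-(methoxymethoxy)-3-(3-methylbut-2-en-1-yl)phenyl]propanoate
Conditions: Cs2CO3 (20 mol%), DMF, 70 °C
Reagents that add atoms: none
Why: SN2 opening of a 2,2-disubstituted epoxide by phenoxide at the unsubstituted CH2 terminus forms the O1–C2 ether with the stereocentre untouched, and the tertiary alkoxide set free deprotonates the next phenol, so base is needed only in catalytic amount.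

Step 13
Reactants: 23 methyl (2S)-3-[2-bromo-5-methoxy-3-(methoxymethoxy)-6-(3-methylbut-2-en-1-yl)phenoxy]-2-hydroxy-2-[2-methoxy-4-(methoxymethoxy)-3-(3-methylbut-2-en-1-yl)phenyl]propanoate
Product: 25 (3S)-3-hydroxy-7-methoxy-3-[2-methoxy-4-(methoxymethoxy)-3-(3-methylbut-2-en-1-yl)phenyl]-5-(methoxymethoxy)-8-(3-methylbut-2-en-1-yl)-2,3-dihydro-4H-chromen-4-one, via sodium alkoxide aryllithium 24 (not isolated)
Conditions: NaH, THF, 0 °C; then t-BuLi (2.1 equiv), −78 → −20 °C; aq NH4Cl
Reagents that add atoms: none
Why: Parham cyclization: with the tertiary hydroxyl parked as its sodium alkoxide, bromine–lithium exchange is faster than addition of t-BuLi to the ester, and the aryllithium acylates intramolecularly (6-exo-trig) to close ring C at C4–C4a, the stereocentre having no α-hydrogen and staying untouched.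

Step 14
Reactants: 25 (3S)-3-hydroxy-7-methoxy-3-[2-methoxy-4-(methoxymethoxy)-3-(3-methylbut-2-en-1-yl)phenyl]-5-(methoxymethoxy)-8-(3-methylbut-2-en-1-yl)-2,3-dihydro-4H-chromen-4-one
Product: 26 sophonorol F, (3S)-3,5-dihydroxy-3-[4-hydroxy-2-methoxy-3-(3-methylbut-2-en-1-yl)phenyl]-7-methoxy-8-(3-methylbut-2-en-1-yl)-2,3-dihydro-4H-chromen-4-one
Conditions: 3 M aq HCl, MeOH, 40 °C
Reagents that add atoms: none
Why: Acid-catalysed acetal methanolysis removes both aryl MOM ethers (the one peri to the C4 carbonyl fastest) under conditions mild enough that the prenyl groups and the tertiary alcohol should stay in place.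

**Compound list**

1 | 4-bromo-3-methoxyphenol | COc1cc(O)ccc1Br | starting material
2 | 1-bromo-2-methoxy-4-(methoxymethoxy)benzene | COCOc1ccc(Br)c(OC)c1 | intermediate
3 | prenyl bromide (1-bromo-3-methylbut-2-ene) | CC(C)=CCBr | starting material
4 | [3-bromo-2-methoxy-6-(methoxymethoxy)phenyl]lithium | COCOc1ccc(Br)c(OC)c1[Li] | intermediate
5 | 1-bromo-2-methoxy-4-(methoxymethoxy)-3-(3-methylbut-2-en-1-yl)benzene | COCOc1ccc(Br)c(OC)c1CC=C(C)C | intermediate
6 | dimethyl oxalate | COC(=O)C(=O)OC | starting material
7 | [2-methoxy-4-(methoxymethoxy)-3-(3-methylbut-2-en-1-yl)phenyl]lithium | COCOc1ccc([Li])c(OC)c1CC=C(C)C | intermediate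
8 | methyl 2-[2-methoxy-4-(methoxymethoxy)-3-(3-methylbut-2-en-1-yl)phenyl]-2-oxoacetate | COC(=O)C(=O)c1ccc(OCOC)c(CC=C(C)C)c1OC | intermediate
9 | methyl 2-[2-methoxy-4-(methoxymethoxy)-3-(3-methylbut-2-en-1-yl)phenyl]-2-[2-(4-methylbenzenesulfonyl)hydrazinylidene]acetate | COC(=O)C(=NNS(=O)(=O)c1ccc(C)cc1)c1ccc(OCOC)c(CC=C(C)C)c1OC | intermediate
10 | methyl 2-diazo-2-[2-methoxy-4-(methoxymethoxy)-3-(3-methylbut-2-en-1-yl)phenyl]acetate | COC(=O)C(=[N+]=[N-])c1ccc(OCOC)c(CC=C(C)C)c1OC | intermediate
11 | formaldehyde | C=O | starting material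
12 | water | O | starting material
13 | 1-methoxy-2-[2-methoxy-4-(methoxymethoxy)-3-(3-methylbut-2-en-1-yl)phenyl]ethene-1,2-diol (enol of the mandelate) | COC(O)=C(O)c1ccc(OCOC)c(CC=C(C)C)c1OC | intermediate
14 | methyl (2S)-2,3-dihydroxy-2-[2-methoxy-4-(methoxymethoxy)-3-(3-methylbut-2-en-1-yl)phenyl]propanoate | OC[C@@](O)(c1ccc(OCOC)c(CC=C(C)C)c1OC)C(=O)OC | intermediate
15 | 5-methoxyresorcinol | COc1cc(O)cc(O)c1 | starting material
16 | 1-methoxy-3,5-bis(methoxymethoxy)benzene | COCOc1cc(OC)cc(OCOC)c1 | intermediate
17 | [4-methoxy-2,6-bis(methoxymethoxy)phenyl]lithium | COCOc1cc(OC)cc(OCOC)c1[Li] | intermediate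
18 | 2-bromo-5-methoxy-1,3-bis(methoxymethoxy)benzene | COCOc1cc(OC)cc(OCOC)c1Br | intermediate
19 | 2-bromo-5-methoxy-3-(methoxymethoxy)phenol | COCOc1cc(OC)cc(O)c1Br | intermediate
20 | 2-bromo-5-methoxy-3-(methoxymethoxy)-6-(3-methylbut-2-en-1-yl)phenol | COCOc1cc(OC)c(CC=C(C)C)c(O)c1Br | intermediate
21 | methyl (2S)-2-hydroxy-3-(methanesulfonyloxy)-2-[2-methoxy-4-(methoxymethoxy)-3-(3-methylbut-2-en-1-yl)phenyl]propanoate | CS(=O)(=O)OC[C@@](O)(c1ccc(OCOC)c(CC=C(C)C)c1OC)C(=O)OC | intermediate
22 | methyl (2S)-2-[2-methoxy-4-(methoxymethoxy)-3-(3-methylbut-2-en-1-yl)phenyl]oxirane-2-carboxylate | C1O[C@]1(c2ccc(OCOC)c(CC=C(C)C)c2OC)C(=O)OC | intermediate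
23 | methyl (2S)-3-[2-bromo-5-methoxy-3-(methoxymethoxy)-6-(3-methylbut-2-en-1-yl)phenoxy]-2-hydroxy-2-[2-methoxy-4-(methoxymethoxy)-3-(3-methylbut-2-en-1-yl)phenyl]propanoate | COCOc1cc(OC)c(CC=C(C)C)c(OC[C@@](O)(c2ccc(OCOC)c(CC=C(C)C)c2OC)C(=O)OC)c1Br | intermediate
24 | sodium alkoxide and aryllithium of 23 (lithium at the former C–Br carbon, sodium on the tertiary oxygen, 2S) | COCOc1cc(OC)c(CC=C(C)C)c(OC[C@@](O[Na])(c2ccc(OCOC)c(CC=C(C)C)c2OC)C(=O)OC)c1[Li] | intermediate
25 | (3S)-3-hydroxy-7-methoxy-3-[2-methoxy-4-(methoxymethoxy)-3-(3-methylbut-2-en-1-yl)phenyl]-5-(methoxymethoxy)-8-(3-methylbut-2-en-1-yl)-2,3-dihydro-4H-chromen-4-one | COc1cc(OCOC)c2c(c1CC=C(C)C)OC[C@@](O)(c1ccc(OCOC)c(CC=C(C)C)c1OC)C2=O | intermediate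
26 | sophonorol F, (3S)-3,5-dihydroxy-3-[4-hydroxy-2-methoxy-3-(3-methylbut-2-en-1-yl)phenyl]-7-methoxy-8-(3-methylbut-2-en-1-yl)-2,3-dihydro-4H-chromen-4-one | COc1cc(O)c2c(c1CC=C(C)C)OC[C@@](O)(c1ccc(O)c(CC=C(C)C)c1OC)C2=O | target

**Step count and risks**

Total step count: 14. Longest linear sequence: 10 steps (steps 1–6 and 11–14); the ring A branch (steps 7–10) joins at step 12.

Steps most likely to fail:

1. Step 6 (three-component coupling). The 1,2-proton shift within the water ylide may outrun aldol capture, so that plain O–H insertion results, or capture may occur without useful facial control on the small formaldehyde acceptor. The fallback uses known chemistry, sets out from glyoxylate 8 and returns at epoxide 22.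
 - Wittig methylenation of 8 (Ph3P=CH2, THF, 0 °C) should give methyl 2-[2-methoxy-4-(methoxymethoxy)-3-(3-methylbut-2-en-1-yl)phenyl]prop-2-enoate F1.
 - Reduction with i-Bu2AlH (CH2Cl2, −78 °C) should give 2-[2-methoxy-4-(methoxymethoxy)-3-(3-methylbut-2-en-1-yl)phenyl]prop-2-en-1-ol F2.
 - Sharpless asymmetric epoxidation (Ti(Oi-Pr)4, D-(−)-diethyl tartrate, t-BuOOH, 4 Å molecular sieves, CH2Cl2, −20 °C) oxidises only the allylic alcohol alkene and leaves the isolated prenyl group alone. It is expected to give [(2R)-2-[2-methoxy-4-(methoxymethoxy)-3-(3-methylbut-2-en-1-yl)phenyl]oxiran-2-yl]methanol F3; the tartrate antipode is fixed by the usual mnemonic.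
 - Oxidation of the primary alcohol with TEMPO/PhI(OAc)2 in buffered aqueous MeCN should give (2S)-2-[2-methoxy-4-(methoxymethoxy)-3-(3-methylbut-2-en-1-yl)phenyl]oxirane-2-carboxylic acid F4. No strongly basic step is used on F3, so that epoxide migration cannot erode the configuration.
 - Methylation (MeI, K2CO3, DMF) gives 22.

2. Step 13 (Parham cyclization). The aryllithium may be quenched by proton transfer, or the alkyllithium may add to the ester before ring closure, and the alkoxide next to the new ketone may be lost to further addition. The fallback sets out from 23 and returns at target 26.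
 - Silylation of the tertiary hydroxyl (Et3SiOTf, 2,6-lutidine, CH2Cl2, 0 °C) should give methyl (2S)-3-[2-bromo-5-methoxy-3-(methoxymethoxy)-6-(3-methylbut-2-en-1-yl)phenoxy]-2-[2-methoxy-4-(methoxymethoxy)-3-(3-methylbut-2-en-1-yl)phenyl]-2-(triethylsilyloxy)propanoate F5.
 - Exchange and acylation with t-BuLi alone (2.1 equiv, THF, −78 °C), now free of any acidic or anionic oxygen, should give (3S)-7-methoxy-3-[2-methoxy-4-(methoxymethoxy)-3-(3-methylbut-2-en-1-yl)phenyl]-5-(methoxymethoxy)-8-(3-methylbut-2-en-1-yl)-3-(triethylsilyloxy)-2,3-dihydro-4H-chromen-4-one F6.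
 - The acid conditions of step 14 then remove the silyl ether together with both MOM groups to give 26.

3. Step 10 (ortho C-prenylation). O-alkylation, para C-alkylation or double alkylation to a dienone may compete with the ortho C-alkylation. The fallback sets out from phenol 19 and returns at 20.
 - O-alkylation with 3-chloro-3-methylbut-1-yne (K2CO3, KI, CuI cat., acetone, reflux) should give 2-bromo-5-methoxy-1-(methoxymethoxy)-3-[(2-methylbut-3-yn-2-yl)oxy]benzene F7.
 - Semihydrogenation (H2, Pd/CaCO3 poisoned with lead, quinoline, EtOAc) should give 2-bromo-5-methoxy-1-(methoxymethoxy)-3-[(2-methylbut-3-en-2-yl)oxy]benzene F8.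
 - Aromatic Claisen rearrangement (N,N-diethylaniline, 120 °C) transfers the allyl unit with allylic inversion to the only free ortho carbon and gives 20 with full regiocontrol.

**Further compounds**

F1 | step 6 | methyl 2-[2-methoxy-4-(methoxymethoxy)-3-(3-methylbut-2-en-1-yl)phenyl]prop-2-enoate | C=C(C(=O)OC)c1ccc(OCOC)c(CC=C(C)C)c1OC
F2 | step 6 | 2-[2-methoxy-4-(methoxymethoxy)-3-(3-methylbut-2-en-1-yl)phenyl]prop-2-en-1-ol | C=C(CO)c1ccc(OCOC)c(CC=C(C)C)c1OC
F3 | step 6 | [(2R)-2-[2-methoxy-4-(methoxymethoxy)-3-(3-methylbut-2-en-1-yl)phenyl]oxiran-2-yl]methanol | C1O[C@]1(c2ccc(OCOC)c(CC=C(C)C)c2OC)CO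
F4 | step 6 | (2S)-2-[2-methoxy-4-(methoxymethoxy)-3-(3-methylbut-2-en-1-yl)phenyl]oxirane-2-carboxylic acid | C1O[C@]1(c2ccc(OCOC)c(CC=C(C)C)c2OC)C(=O)O
F5 | step 13 | methyl (2S)-3-[2-bromo-5-methoxy-3-(methoxymethoxy)-6-(3-methylbut-2-en-1-yl)phenoxy]-2-[2-methoxy-4-(methoxymethoxy)-3-(3-methylbut-2-en-1-yl)phenyl]-2-(triethylsilyloxy)propanoate | COCOc1cc(OC)c(CC=C(C)C)c(OC[C@@](O[Si](CC)(CC)CC)(c2ccc(OCOC)c(CC=C(C)C)c2OC)C(=O)OC)c1Br
F6 | step 13 | (3S)-7-methoxy-3-[2-methoxy-4-(methoxymethoxy)-3-(3-methylbut-2-en-1-yl)phenyl]-5-(methoxymethoxy)-8-(3-methylbut-2-en-1-yl)-3-(triethylsilyloxy)-2,3-dihydro-4H-chromen-4-one | COc1cc(OCOC)c2c(c1CC=C(C)C)OC[C@@](O[Si](CC)(CC)CC)(c1ccc(OCOC)c(CC=C(C)C)c1OC)C2=O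
F7 | step 10 | 2-bromo-5-methoxy-1-(methoxymethoxy)-3-[(2-methylbut-3-yn-2-yl)oxy]benzene | COCOc1cc(OC)cc(OC(C)(C)C#C)c1Br
F8 | step 10 | 2-bromo-5-methoxy-1-(methoxymethoxy)-3-[(2-methylbut-3-en-2-yl)oxy]benzene | COCOc1cc(OC)cc(OC(C)(C)C=C)c1Br
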